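The runs were generated by integration for substances that don't exist; scatter was added.

If every enzyme in a flask kept one pace, the product would be that pace times the time times the loading. So I count turnovers per enzyme per day, a mean turnover frequency: the fraction of substrate turned into product, divided by the days and by the loading of free enzyme.

in all of them: substrate 20 mM; free enzyme 0.0014 mol%
- Friday's: added ligand 0.47 µM; temperature −40 °C; run made earlier
- Tuesday's: added ligand 1.1 µM; temperature −15 °C; run made earlier
- maple: added ligand 0.80 µM; temperature −35 °C; time 8.0 d
- oak: added ligand 1.3 µM; temperature 5 °C; time 2.5 d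

- Friday's (time / d: product / %): 2.08: 0.4; 5.00: 1.7; 10.0: 2.7; 25.0: 7.0
- Tuesday's (time / d: product / %): 0.625: 3.4; 1.25: 6.4; 3.00: 15.0; 6.00: 28.7

(standard deviation of a reading: 0.3 percentage points)

* which one finishes higher in amount of product, in percent of the substrate charged ("neither" within 2 percentage points) (maple / oak / neither)
* amount of product at the end, in percent of the substrate charged, maple
* amount of product at the end, in percent of the substrate charged, oak



Read at its last point, Tuesday's run gives a pace of 3420 d⁻¹, and Friday's run gives 200 d⁻¹. These are readings with their scatter, and Tuesday's is 17.1 times Friday's, with warmth and added ligand both changed.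

Two of us part at oak. The forecast carries the climb on along a temperature line and centres on a weak effect of the added ligand: “Ligand is in excess over enzyme (0.28 µM) in all runs, so I centre on a weak ligand effect.” It gives maple 4.5% (range 3% to 7%) and oak 60% (range 42% to 80%), with oak ahead. For oak that means a pace of 17100 d⁻¹.

I read the excess the other way. Oak holds 4.64 added ligand per enzyme, enough by count to hold each enzyme, and I take a held enzyme to make nothing. So I refuse to carry the climb past Tuesday's run and keep Tuesday's pace. Over 2.5 d that gives oak 12.0%, which still puts oak ahead of the forecast's maple.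

The flasks give oak ahead, with maple at 4.60% and oak at 27.0%. Oak's figure is 33 percentage points under the forecast and 15 points over mine.

    substrate + free enzyme ⇌ starting complex (K = 31.0 M⁻¹, k = 1.30 × 10⁷ M⁻¹ h⁻¹, Ea = 37.0 kJ mol⁻¹, ΔH = −48.0 kJ mol⁻¹)
    starting complex ⇌ free enzyme + product (K = 0.0460 M, k = 2200 h⁻¹, Ea = 66.0 kJ mol⁻¹, ΔH = −67.0 kJ mol⁻¹)
    free enzyme + added ligand ⇌ idle complex, settled at all times (K = 1.40 × 10⁶ M⁻¹, ΔH = 20.0 kJ mol⁻¹)
    free enzyme → unfolded enzyme (k = 6.20 × 10⁻⁵ h⁻¹, Ea = 254 kJ mol⁻¹)
    (constants at 5 °C)

Maple lies inside the forecast's range, and that cold side is the line's region: starting complex is nearly all of maple's catalyst, 93.8% at 8.00 d. Oak's pace is 7730 d⁻¹, twice Tuesday's and below the forecast's. Oak's recipe at −20 °C makes 7.97%, a pace of 2280 d⁻¹, with starting complex at 71.4%. In oak, starting complex was made as fast as it was used, a ratio of 1.00 at 1.08 d, while the step to free enzyme and product ran from starting complex at 16.6% of the catalyst charged at 1.25 d. By 2.50 d oak's idle complex stood at 52.6% of the catalyst charged and its starting complex at 14.7%.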